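**Retrosynthetic overview**
- The 1,4-dioxane ring is the only ring formed and is closed last, by making the benzylic C–O bond. The nucleophile is the methoxy oxygen of a eugenol-derived aryl ether; it attacks the benzylic cation and then loses its methyl as MeBr (demethylative cycloetherification, stereoconvergent, trans).
- The open-chain carbinol comes from (3,4,5-trimethoxyphenyl)magnesium bromide and an α-aryloxypropanal generated in the flask from the corresponding ester.
- The ester comes from eugenol and ethyl (S)-lactate by Mitsunobu C–O coupling with inversion. This fixes the methyl-bearing centre as R and the regiochemistry, because the free OH of eugenol is para to the allyl group.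
- Both benzene rings are bought.

Assumption: the SMILES is read as the trans-(2R,3R) isomer (aryl-bearing and methyl-bearing carbons both R); all starting materials are catalogue chemicals.

**Step 1**
Reactants: 1 eugenol (4-allyl-2-methoxyphenol); 2 ethyl (S)-lactate
Product: 3 ethyl (2R)-2-(4-allyl-2-methoxyphenoxy)propanoate
Conditions: PPh3 (1.2 equiv), DIAD (1.2 equiv), THF, 0 °C → rt
Reagents that add atoms: none
Why: Mitsunobu etherification of a phenol with a secondary α-hydroxy ester is an SN2 displacement on the alkoxyphosphonium ion with clean inversion, so (S)-lactate gives the (R)-aryloxypropanoate that becomes the methyl-bearing centre of the target.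

**Step 2**
Reactants: 4 5-bromo-1,2,3-trimethoxybenzene
Product: 5 (3,4,5-trimethoxyphenyl)magnesium bromide (THF solution, titrated and used directly)
Conditions: Mg turnings (1.2 equiv), I2 (cat.), THF, 50 °C, 2 h
Reagents that add atoms: magnesium, [Mg]
Why: Grignard formation by direct magnesium insertion into an electron-rich aryl bromide; the methoxy groups are inert.

**Step 3**
Reactants: 3 ethyl (2R)-2-(4-allyl-2-methoxyphenoxy)propanoate; 5 (3,4,5-trimethoxyphenyl)magnesium bromide
Product: 8 (1RS,2R)-2-(4-allyl-2-methoxyphenoxy)-1-(3,4,5-trimethoxyphenyl)propan-1-ol (both C1 epimers carried on together), via aluminium hemiacetal 6 (not isolated), via aldehyde 7 (not isolated)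
Conditions: iBu2AlH (1.1 equiv), CH2Cl2, −78 °C, 1 h; then 5 (2.5 equiv, THF), −78 → 0 °C; aq. potassium sodium tartrate
Reagents that add atoms: none
Why: One-pot partial ester reduction/Grignard addition: iBu2AlH stops at the tetrahedral aluminium hemiacetal at −78 °C, and the aryl Grignard releases and traps the aldehyde in the same flask, so the epimerisable α-aryloxy aldehyde is never isolated and the (R) centre is kept; the new carbinol centre forms as a mixture, which does not matter because step 4 erases it.

**Step 4**
Reactants: 8 (1RS,2R)-2-(4-allyl-2-methoxyphenoxy)-1-(3,4,5-trimethoxyphenyl)propan-1-ol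
Product: 11 (2R,3R)-6-allyl-2-methyl-3-(3,4,5-trimethoxyphenyl)-2,3-dihydro-1,4-benzodioxine (trans; the target), via benzylic bromide 9 (not isolated), via methyloxonium bromide 10 (not isolated)
Conditions: TMSBr (1.3 equiv), CH2Cl2, 0 °C, 30 min; then CH2Cl2/HFIP 4:1 (0.02 M), nBu4NBr (20 mol%), 40 °C
Reagents that add atoms: none
Why: Proposed new method: stereoconvergent demethylative cycloetherification. TMSBr converts the benzylic alcohol into the bromide (precedented for guaiacyl β-ether carbinols). In the ionising medium both epimeric bromides give the same 3,4,5-trimethoxybenzyl cation, which is captured through a six-membered transition state by the only methoxy oxygen within reach (the eugenol OMe), giving an aryl(alkyl)methyloxonium ion. Bromide then removes the methyl by SN2 (MeBr leaves), which makes the ring closure irreversible and frees the ether oxygen without any separate, unselective demethylation among the four ArOMe groups. The benzylic centre is set trans to the fixed (R)-methyl centre because oxonium formation is reversible, the trans-diequatorial ring is favoured, and traces of HBr re-ionise the benzylic C–O bond of any cis ether. The closest known reaction types are Winstein MeO-n neighbouring-group participation (o-anisyl oxygen giving dihydrobenzofuran with loss of the methyl group) and Larock demethylative cyclisation of 2-alkynylanisoles. It has not been shown for benzylic cations closing to 2-aryl-1,4-benzodioxanes.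

**Compound list**
1 | eugenol (4-allyl-2-methoxyphenol) | C=CCc1ccc(O)c(OC)c1 | starting material
2 | ethyl (S)-lactate | C[C@H](O)C(=O)OCC | starting material
3 | ethyl (2R)-2-(4-allyl-2-methoxyphenoxy)propanoate | CCOC(=O)[C@@H](C)Oc1ccc(CC=C)cc1OC | intermediate
4 | 5-bromo-1,2,3-trimethoxybenzene | COc1cc(Br)cc(OC)c1OC | starting material
5 | (3,4,5-trimethoxyphenyl)magnesium bromide | COc1cc([Mg]Br)cc(OC)c1OC | intermediate
6 | aluminium hemiacetal: diisobutylaluminium alkoxide of the ethyl hemiacetal of aldehyde 7, (2R) at the aryloxy carbon | CCOC(O[Al](CC(C)C)CC(C)C)[C@@H](C)Oc1ccc(CC=C)cc1OC | intermediate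
7 | (2R)-2-(4-allyl-2-methoxyphenoxy)propanal | O=C[C@@H](C)Oc1ccc(CC=C)cc1OC | intermediate
8 | (1RS,2R)-2-(4-allyl-2-methoxyphenoxy)-1-(3,4,5-trimethoxyphenyl)propan-1-ol | COc1cc(cc(OC)c1OC)C(O)[C@@H](C)Oc1ccc(CC=C)cc1OC | intermediate
9 | 4-allyl-1-{[(1RS,2R)-1-bromo-1-(3,4,5-trimethoxyphenyl)propan-2-yl]oxy}-2-methoxybenzene (benzylic bromide) | COc1cc(cc(OC)c1OC)C(Br)[C@@H](C)Oc1ccc(CC=C)cc1OC | intermediate
10 | O-methyl oxonium bromide of 11 (methyl on the ring oxygen bonded to the benzylic carbon; trans, both ring carbons R) | C=CCc1ccc2c(c1)[O+](C)[C@H](c1cc(OC)c(OC)c(OC)c1)[C@@H](C)O2.[Br-] | intermediate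
11 | (2R,3R)-6-allyl-2-methyl-3-(3,4,5-trimethoxyphenyl)-2,3-dihydro-1,4-benzodioxine (trans) | C=CCc1ccc2c(c1)O[C@H](c1cc(OC)c(OC)c(OC)c1)[C@@H](C)O2 | target

**Totals**
Total step count: 4. Longest linear sequence: 3 steps (steps 1, 3 and 4; step 2 is the side branch).

**Steps most likely to fail**

Step 4 (the proposed new demethylative cyclisation). The risks are loss of the β-hydrogen from the benzylic cation (enol ether, then arylacetone plus eugenol), Friedel–Crafts oligomers, incomplete cis → trans equilibration, and HBr addition to the allyl group. The fallback uses known chemistry, sets out from 3 and comes back at 11. Compound 3 carries only one aryl methyl ether, so BBr3 (CH2Cl2, −78 → −20 °C) cleaves it without a selectivity problem. The freed phenol closes onto the ethyl ester (TsOH cat., toluene, 50 °C) to give the lactone (3R)-7-allyl-3-methyl-1,4-benzodioxin-2(3H)-one F1. Reduction with iBu2AlH (CH2Cl2, −78 °C) gives the lactol (2RS,3R)-7-allyl-3-methyl-2,3-dihydro-1,4-benzodioxin-2-ol F2. Excess 5 (3 equiv, THF, −40 → 0 °C) adds to its open hydroxy-aldehyde form and gives the free phenol carbinol (1RS,2R)-2-(4-allyl-2-hydroxyphenoxy)-1-(3,4,5-trimethoxyphenyl)propan-1-ol F3. F3 is then closed by the established acid-mediated dehydrative cyclisation of an ortho-hydroxyphenoxy benzylic alcohol (BF3·OEt2, CH2Cl2, 0 °C), which is trans-selective through the same benzylic cation, to give 11.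

Step 3 (one-pot reduction/arylation). The risks are over-reduction to the primary alcohol, incomplete collapse of the aluminium hemiacetal, and partial epimerisation of the aldehyde. The fallback sets out from 3 and comes back at 8. Compound 3 is converted directly into the Weinreb amide (2R)-2-(4-allyl-2-methoxyphenoxy)-N-methoxy-N-methylpropanamide F4 (MeNHOMe·HCl, iPrMgCl, THF, −20 °C). Addition of 5 (THF, 0 °C) stops at the ketone (2R)-2-(4-allyl-2-methoxyphenoxy)-1-(3,4,5-trimethoxyphenyl)propan-1-one F5. NaBH4 (MeOH, 0 °C) reduces F5 to 8; either carbinol epimer serves.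

Step 1 (Mitsunobu). The risks are sluggish coupling of the ortho-substituted phenol and difficult removal of Ph3PO and the hydrazine by-product on scale. The fallback sets out from 2 and comes back at 3. Compound 2 is converted into ethyl (2S)-2-(tosyloxy)propanoate F6 (TsCl, Et3N, DMAP cat., CH2Cl2, 0 °C). F6 is displaced by the phenoxide of 1 (K2CO3, MeCN, 60 °C) in an SN2 alkylation with inversion, the industrial aryloxypropionate method, to give 3.

**Further compounds**
F1 | step 4 | (3R)-7-allyl-3-methyl-1,4-benzodioxin-2(3H)-one | C[C@H]1Oc2ccc(CC=C)cc2OC1=O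
F2 | step 4 | (2RS,3R)-7-allyl-3-methyl-2,3-dihydro-1,4-benzodioxin-2-ol | C[C@H]1Oc2ccc(CC=C)cc2OC1O
F3 | step 4 | (1RS,2R)-2-(4-allyl-2-hydroxyphenoxy)-1-(3,4,5-trimethoxyphenyl)propan-1-ol | COc1cc(cc(OC)c1OC)C(O)[C@@H](C)Oc1ccc(CC=C)cc1O
F4 | step 3 | (2R)-2-(4-allyl-2-methoxyphenoxy)-N-methoxy-N-methylpropanamide | CON(C)C(=O)[C@@H](C)Oc1ccc(CC=C)cc1OC
F5 | step 3 | (2R)-2-(4-allyl-2-methoxyphenoxy)-1-(3,4,5-trimethoxyphenyl)propan-1-one | COc1cc(cc(OC)c1OC)C(=O)[C@@H](C)Oc1ccc(CC=C)cc1OC
F6 | step 1 | ethyl (2S)-2-(tosyloxy)propanoate | C[C@H](OS(=O)(=O)c1ccc(C)cc1)C(=O)OCC
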